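**Plan**

- Retrosynthesis: the four O–alkyl bonds are cut first (three aryl OMe and the C7–OEt). Ring A is then cut at C8–C8a, C7–C8, C5–C6 and C4a–C5, which leaves a 4-pyranon-2-yl diazomethyl ketone and ethoxyacetylene.
- Enabling feature: ring A (C4a, C5, C6, C7, C8, C8a) is a resorcinol with meta oxygens on C5 and C7, fused to ring C through the C4a=C8a bond of a 4-pyranone. A pyranonylketene and an ynol ether assemble exactly this pattern.
- Further cuts: the CO–CHN2 bond (back to a pyranone-2-carboxylic acid), ring C at O1–C8a, the two Claisen bonds C4a–C8a and C3–C4, and the ketone bond C2–C3.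
- Forward: ring B is purchased. The chain is joined by acyl cross-coupling (C2–C3), acetyl Claisen (C3–C4) and oxalyl Claisen (C4a–C8a). Ring C closes by acid cyclodehydration (O1–C8a), ring A closes last by benzannulation, and global dealkylation ends the route.
- Stereochemistry: the target has no stereocentre and no stereogenic double bond. The transient centres of the key step vanish on aromatization.

Key step: step 6

Assumption: flavone numbering (O1, C2, C3, C4, C4a, C5 to C8, C8a) is used for atoms of all pyranone and chromone intermediates, and β-dicarbonyl intermediates are drawn and named as keto tautomers although they should be largely enolised.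

**Step 1**
Reactants: 1 3,4,5-trimethoxybenzoyl chloride; 2 1-bromo-4-methylpentane
Product: 4 5-methyl-1-(3,4,5-trimethoxyphenyl)hexan-1-one, via (4-methylpentyl)magnesium bromide 3 (not isolated)
Conditions: 2, Mg, I2 (cat.), THF, 40 °C; then 1, Fe(acac)3 (3 mol %), THF, −78 °C; aq. NH4Cl
Reagents that add atoms: none
Why: Iron-catalysed acylation of an alkyl Grignard reagent by an aroyl chloride (Kumada-type acyl cross-coupling) is fast at −78 °C and should stop at the ketone because coupling outruns carbonyl addition.

**Step 2**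
Reactants: 4 5-methyl-1-(3,4,5-trimethoxyphenyl)hexan-1-one
Product: 5 2-(3-methylbutyl)-1-(3,4,5-trimethoxyphenyl)butane-1,3-dione
Conditions: NaH (2.5 equiv), EtOAc (4 equiv), THF, 0 °C → reflux; 1 M HCl
Reagents that add atoms: ethyl acetate, CCOC(C)=O
Why: In this crossed Claisen condensation the ketone has only one enolisable position, and deprotonation of the resulting 2-alkyl-1,3-diketone should pull the equilibrium to product.

**Step 3**
Reactants: 5 2-(3-methylbutyl)-1-(3,4,5-trimethoxyphenyl)butane-1,3-dione; 6 diethyl oxalate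
Product: 7 ethyl 5-(3-methylbutyl)-2,4,6-trioxo-6-(3,4,5-trimethoxyphenyl)hexanoate
Conditions: LiN(i-Pr)2 (2.2 equiv), THF, −78 → 0 °C; cannulated into 6 (3 equiv), THF, −78 °C; 1 M HCl
Reagents that add atoms: none
Why: Double deprotonation gives the 1,3-dianion, whose more basic methyl-derived terminus should undergo Claisen acylation by the non-enolisable oxalate, while inverse addition into excess oxalate limits double addition and proton return from the product.

**Step 4**
Reactants: 7 ethyl 5-(3-methylbutyl)-2,4,6-trioxo-6-(3,4,5-trimethoxyphenyl)hexanoate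
Product: 9 5-(3-methylbutyl)-4-oxo-6-(3,4,5-trimethoxyphenyl)-4H-pyran-2-carboxylic acid, via pyranone ethyl ester 8 (not isolated)
Conditions: AcOH, 6 M aq. HCl, 100 °C
Reagents that add atoms: water, O
Why: Acid-catalysed cyclodehydration of a 1,3,5-tricarbonyl compound (6-exo-trig attack of the aryl ketone enol oxygen on the α-keto ester carbonyl, then loss of water) is the classical 4-pyranone synthesis, and the same medium should hydrolyse the activated ester while sparing the aryl methyl ethers.

**Step 5**
Reactants: 9 5-(3-methylbutyl)-4-oxo-6-(3,4,5-trimethoxyphenyl)-4H-pyran-2-carboxylic acid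
Product: 11 2-diazo-1-[5-(3-methylbutyl)-4-oxo-6-(3,4,5-trimethoxyphenyl)-4H-pyran-2-yl]ethan-1-one, via acid chloride 10 (not isolated)
Conditions: (COCl)2 (1.2 equiv), DMF (cat.), CH2Cl2, 0 °C → rt, evaporate; CH2N2 (3 equiv), Et2O, 0 °C
Reagents that add atoms: diazomethane, C=[N+]=[N-]
Why: C-acylation of diazomethane by an acid chloride (first stage of the Arndt–Eistert sequence) should give the diazomethyl ketone, since a second equivalent of diazomethane removes the HCl and acylation at 0 °C is much faster than dipolar cycloaddition to the pyranone double bond.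

**Step 6**
Reactants: 11 2-diazo-1-[5-(3-methylbutyl)-4-oxo-6-(3,4,5-trimethoxyphenyl)-4H-pyran-2-yl]ethan-1-one; 12 ethoxyacetylene
Product: 17 7-ethoxy-5-hydroxy-3-(3-methylbutyl)-2-(3,4,5-trimethoxyphenyl)-4H-chromen-4-one, via pyranonylketene 13 (not isolated), via cyclobutenone 14 (not isolated), via dienylketene 15 (not isolated), via cyclohexadienone 16 (not isolated)
Conditions: 12 (3 equiv), ClCH2CH2Cl, hν (365 nm, Pyrex), rt; then 80 °C
Reagents that add atoms: none
Why: Light expels N2 from 11 with 1,2-shift of the pyranonyl group (Wolff rearrangement, forming C8–C8a) to give ketene 13, whose carbonyl carbon is attacked by the nucleophilic CH terminus of the ynol ether in a (2+2) cycloaddition that forms C5–C6 and C7–C8 and gives cyclobutenone 14. Warming opens 14 by reversible four-electron electrocyclic cleavage to dienylketene 15, and ring A then closes by a thermal disrotatory six-electron electrocyclization of the ketene carbon C5 onto the pyranone CH carbon C4a, followed by enolization of dienone 16 to the phenol. The closest known reaction type is the second-generation Danheiser benzannulation of α,β-unsaturated and heteroaryl α-diazo ketones with alkoxy- and siloxyalkynes, to which 11 belongs as a cyclic β-oxygenated vinyl diazo ketone. No stereocentre is created, since the transient centres of 14 and 16 are lost on ring opening and tautomerization. Two selectivities are needed: the orientation of the (2+2) step, which the polarization of ethoxyacetylene fixes so that OEt lands on C7 and OH on C5, and the site of ring closure, which is unambiguous because the only carbon neighbour of C8a in ring C is C4a, the other neighbour being O1. The C4a=C8a bond is a vinylogous ester alkene and not a benzenoid bond, so closure costs no aromaticity, and only the dienylketene isomer with the pyranone turned inward can cyclize while the outward isomer should revert to 14.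

**Step 7**
Reactants: 17 7-ethoxy-5-hydroxy-3-(3-methylbutyl)-2-(3,4,5-trimethoxyphenyl)-4H-chromen-4-one
Product: 18 asplenetin (5,7-dihydroxy-3-(3-methylbutyl)-2-(3,4,5-trihydroxyphenyl)-4H-chromen-4-one)
Conditions: BBr3 (10 equiv), CH2Cl2, −78 °C → rt; H2O, 0 °C
Reagents that add atoms: none
Why: BBr3 cleaves aryl methyl and ethyl ethers by Lewis acid complexation and bromide attack on the alkyl group, the saturated 3-methylbutyl chain and the chromone are inert to it, and hydrolysis of the aryl borates should release all five phenols.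

**Compound list**

1 | 3,4,5-trimethoxybenzoyl chloride | COc1cc(C(=O)Cl)cc(OC)c1OC | starting material
2 | 1-bromo-4-methylpentane | CC(C)CCCBr | starting material
3 | (4-methylpentyl)magnesium bromide | CC(C)CCC[Mg]Br | intermediate
4 | 5-methyl-1-(3,4,5-trimethoxyphenyl)hexan-1-one | CC(C)CCCC(=O)c1cc(OC)c(OC)c(OC)c1 | intermediate
5 | 2-(3-methylbutyl)-1-(3,4,5-trimethoxyphenyl)butane-1,3-dione (racemic, enolisable) | CC(=O)C(CCC(C)C)C(=O)c1cc(OC)c(OC)c(OC)c1 | intermediate
6 | diethyl oxalate | CCOC(=O)C(=O)OCC | starting material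
7 | ethyl 5-(3-methylbutyl)-2,4,6-trioxo-6-(3,4,5-trimethoxyphenyl)hexanoate (racemic, enolisable) | CCOC(=O)C(=O)CC(=O)C(CCC(C)C)C(=O)c1cc(OC)c(OC)c(OC)c1 | intermediate
8 | ethyl 5-(3-methylbutyl)-4-oxo-6-(3,4,5-trimethoxyphenyl)-4H-pyran-2-carboxylate | CCOC(=O)c1cc(=O)c(CCC(C)C)c(-c2cc(OC)c(OC)c(OC)c2)o1 | intermediate
9 | 5-(3-methylbutyl)-4-oxo-6-(3,4,5-trimethoxyphenyl)-4H-pyran-2-carboxylic acid | OC(=O)c1cc(=O)c(CCC(C)C)c(-c2cc(OC)c(OC)c(OC)c2)o1 | intermediate
10 | 5-(3-methylbutyl)-4-oxo-6-(3,4,5-trimethoxyphenyl)-4H-pyran-2-carbonyl chloride | ClC(=O)c1cc(=O)c(CCC(C)C)c(-c2cc(OC)c(OC)c(OC)c2)o1 | intermediate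
11 | 2-diazo-1-[5-(3-methylbutyl)-4-oxo-6-(3,4,5-trimethoxyphenyl)-4H-pyran-2-yl]ethan-1-one | [N-]=[N+]=CC(=O)c1cc(=O)c(CCC(C)C)c(-c2cc(OC)c(OC)c(OC)c2)o1 | intermediate
12 | ethoxyacetylene (ethoxyethyne) | CCOC#C | starting material
13 | 2-[5-(3-methylbutyl)-4-oxo-6-(3,4,5-trimethoxyphenyl)-4H-pyran-2-yl]ethen-1-one | O=C=Cc1cc(=O)c(CCC(C)C)c(-c2cc(OC)c(OC)c(OC)c2)o1 | intermediate
14 | 3-ethoxy-4-[5-(3-methylbutyl)-4-oxo-6-(3,4,5-trimethoxyphenyl)-4H-pyran-2-yl]cyclobut-2-en-1-one (racemic) | CCOC1=CC(=O)C1c1cc(=O)c(CCC(C)C)c(-c2cc(OC)c(OC)c(OC)c2)o1 | intermediate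
15 | (3E)-3-ethoxy-4-[5-(3-methylbutyl)-4-oxo-6-(3,4,5-trimethoxyphenyl)-4H-pyran-2-yl]buta-1,3-dien-1-one | O=C=C/C(OCC)=C\c1cc(=O)c(CCC(C)C)c(-c2cc(OC)c(OC)c(OC)c2)o1 | intermediate
16 | 7-ethoxy-3-(3-methylbutyl)-2-(3,4,5-trimethoxyphenyl)-4aH-chromene-4,5-dione (racemic) | CCOC1=CC(=O)C2C(=C1)OC(-c1cc(OC)c(OC)c(OC)c1)=C(CCC(C)C)C2=O | intermediate
17 | 7-ethoxy-5-hydroxy-3-(3-methylbutyl)-2-(3,4,5-trimethoxyphenyl)-4H-chromen-4-one | CCOc1cc(O)c2c(c1)oc(-c1cc(OC)c(OC)c(OC)c1)c(CCC(C)C)c2=O | intermediate
18 | asplenetin, 5,7-dihydroxy-3-(3-methylbutyl)-2-(3,4,5-trihydroxyphenyl)-4H-chromen-4-one | CC(C)CCc1c(-c2cc(O)c(O)c(O)c2)oc2cc(O)cc(O)c2c1=O | target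

**Step count and risks**

Total step count: 7. Longest linear sequence: 7 steps (from 1 and 2 to 18).

Steps most likely to fail:

1. Step 6. Excitation of the aryl pyranone chromophore (photoisomerization, internal filtering by the cyclobutenone and the chromone) may compete with nitrogen loss, or the ketene may be diverted before it meets the ynol ether. The fallback generates the same ketene in the dark and sets out from 11. A Wolff rearrangement catalysed by PhCO2Ag with Et3N in aqueous THF at rt should give 2-[5-(3-methylbutyl)-4-oxo-6-(3,4,5-trimethoxyphenyl)-4H-pyran-2-yl]acetic acid F1. (COCl)2 with catalytic DMF in CH2Cl2 converts this into 2-[5-(3-methylbutyl)-4-oxo-6-(3,4,5-trimethoxyphenyl)-4H-pyran-2-yl]acetyl chloride F2. Slow addition of Et3N to F2 and excess 12 in CH2Cl2 at 0 °C → rt dehydrochlorinates F2 to ketene 13, which the ynol ether captures. The fallback comes back to the route at cyclobutenone 14, which is isolable at rt and is then heated in toluene at 80–110 °C to give 17.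

2. Step 3. Proton transfer from the acylated product to unreacted dianion, a second addition to the oxalate, or retro-Claisen fragmentation of the 2-alkyl diketone may erode the acylation. The fallback removes strong base from the C–C bond-forming event and sets out from 5. The dianion (LiN(i-Pr)2, 2.2 equiv, THF, −78 → 0 °C) is trapped with Me3SiCl as trimethyl{[3-(3-methylbutyl)-4-(3,4,5-trimethoxyphenyl)-4-(trimethylsilyloxy)buta-1,3-dien-2-yl]oxy}silane F3, whose enol double-bond geometry is without consequence. Mukaiyama-type acylation of the terminal CH2 of F3 with ethyl chlorooxoacetate (CH2Cl2, −78 °C, catalytic Me3SiOTf) and work-up with aqueous HCl should return the route at 7.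

3. Step 5. The chlorinating agent may activate the pyranone carbonyl toward a 4-chloropyrylium species, liberated HCl may convert the diazo ketone into the chloromethyl ketone, or diazomethane may undergo dipolar cycloaddition to the pyranone double bond during a slow acylation. The fallback is chloride-free and sets out from 9. Isobutyl chloroformate and N-methylmorpholine in THF at −15 °C give the mixed anhydride (2-methylpropoxy)carbonyl 5-(3-methylbutyl)-4-oxo-6-(3,4,5-trimethoxyphenyl)-4H-pyran-2-carboxylate F4. Ethereal CH2N2 at 0 °C is acylated by F4 with loss of CO2 and 2-methylpropan-1-ol, and the route is rejoined at 11.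

**Further compounds**

F1 | step 6 | 2-[5-(3-methylbutyl)-4-oxo-6-(3,4,5-trimethoxyphenyl)-4H-pyran-2-yl]acetic acid | OC(=O)Cc1cc(=O)c(CCC(C)C)c(-c2cc(OC)c(OC)c(OC)c2)o1
F2 | step 6 | 2-[5-(3-methylbutyl)-4-oxo-6-(3,4,5-trimethoxyphenyl)-4H-pyran-2-yl]acetyl chloride | ClC(=O)Cc1cc(=O)c(CCC(C)C)c(-c2cc(OC)c(OC)c(OC)c2)o1
F3 | step 3 | trimethyl{[3-(3-methylbutyl)-4-(3,4,5-trimethoxyphenyl)-4-(trimethylsilyloxy)buta-1,3-dien-2-yl]oxy}silane | C=C(O[Si](C)(C)C)C(CCC(C)C)=C(O[Si](C)(C)C)c1cc(OC)c(OC)c(OC)c1
F4 | step 5 | (2-methylpropoxy)carbonyl 5-(3-methylbutyl)-4-oxo-6-(3,4,5-trimethoxyphenyl)-4H-pyran-2-carboxylate | CC(C)COC(=O)OC(=O)c1cc(=O)c(CCC(C)C)c(-c2cc(OC)c(OC)c(OC)c2)o1
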